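Count amounts per litre of the first phase: 80.0 mM of reagent waits in the second phase for 20 mM of substrate.

    substrate + target → side product (k1 = 0.34 /M/h)
    reagent in the reaction phase ⇌ dormant form (K2 = 6.4, k2 = 0.012 /h)
    substrate + reagent in the reaction phase ⇌ target (K3 = 650 /M, k3 = 7.3 /M/h)
    reagent in the reaction phase ⇌ reagent in the second phase, rate k4*([reagent in the reaction phase] - [reagent in the second phase]/K4) per volume of the first phase (K4 = 1.3, k4 = 0.25 /h)

substrate 20 mM; reagent in the second phase 80.0 mM; time 30 h; volume of the second phase over the first 2.0

- elm: doubling the transfer coefficient of step 4, all else as stated
- maple: doubling the amount of reagent in the second phase, all else as stated

- in percentages every species weighs as the substrate in it: one side product counts as two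
- in the second phase: reagent in the second phase; everything else is in the first
- charges count per volume of the first phase; a concentration in a rate is the amount of a species over the volume of its own phase; every rate counts per litre of the first phase
- run time (flask): 30 h

1. amount of target at 30 h, in percent of the substrate charged
2. the change that raises the amount of target at 30 h, in percent of the substrate charged most ("none" if none brings more than 2 percentage points) (elm / maple / none)
3. amount of target at 30 h, in percent of the substrate charged, after maple

Work with the fraction of substrate left, not the fraction made. Let R be the reagent in the reaction phase. Suppose the substrate is bound as target. That takes 20 mM of reagent, and the rest shares out between the phases. With partition ratio P = 1.3 and volume ratio V = 2.0, the second phase holds P times V times R. So R comes to 16.7 mM.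

I leave out the dormant form, because the forward half-life of that drain, 58 h, is longer than the run.

Binding stops when target over substrate equals K times R, with K = 650 /M. So in this reckoning, with side product set aside, the fraction left levels off at F, one over one plus K times R. This gives 8.45%, the binding floor.

With R held, binding is pseudo-first-order. The excess over the floor halves every 5.22 h, which is shorter than the run. So I expect 10.1% left at 30 h. Target then comes to about 89.9%, less what the side step takes; my reckoning stops there.

F holds no transfer coefficient, so elm leaves it alone. Maple's doubled charge gives a floor of 3.81%, a drop of 4.6 percentage points. So I pick maple.

The forecast says 82.6%, maple, and 91.7% after maple: "Elm only removes the lag".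

The flask gives 83.1% of target, and maple is best: it adds 9.1 points and reaches 92.2%, while elm adds 1.1 points. In the flask, half the turnover of transfer into the reaction phase was done by 4.35 h, and at 3.00 h substrate still stood at 85.2%. Binding had 84% of its turnover behind it at 15.0 h, and 11% of the substrate was left at 30.0 h. For a neighbour charged with 50 mM of substrate, F comes to 15.6%; that neighbour reads 16% left, with 16.3% in side product.

The numbers are those of an exercise; no experiment stands behind them.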